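The runs were generated by integration from invented constants, and the scatter is random.

In a one-step world each substrate takes one reagent and stops, and the end of the flask can be read from the charges. Gamma and epsilon show a second step, since double product stands in both, and I take its name at its word: it holds one reagent more than the first step spends. For noon the charges then give 20.0% as the reagent surplus, the reagent charged beyond one per substrate, in percent of the substrate charged. The surplus is reckoned from the two charges, with no time in it.

| flask | substrate | reagent | remark | time |
|---|---|---|---|---|
| gamma | 0.45 M | 0.80 M | run made earlier |  |
| epsilon | 0.45 M | 1.6 M | run made earlier |  |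
| noon | 0.45 M | 0.540 M |  | 2.5 min |
| spring | 0.45 M | 0.900 M |  | 2.5 min |
| dawn | 0.45 M | 1.35 M |  | 2.5 min |

| run | time / min | double product / % | substrate / % |
|---|---|---|---|
| gamma | 0.417 | 21 | 16 |
| gamma | 0.833 | 24 | 7 |
| gamma | 1.33 | 21 | 4 |
| gamma | 1.50 | 19 | 3 |
| gamma | 2.00 | 17 | 2 |
| gamma | 2.50 | 15 | 1 |
| epsilon | 0.200 | 30 | 9 |
| epsilon | 0.333 | 30 | 0 |
| epsilon | 0.500 | 27 | 1 |
| epsilon | 0.833 | 15 | 0 |
| epsilon | 1.50 | 6 | 1 |
| epsilon | 2.50 | 0 | 1 |

(readings scatter by 1.5 percentage points)



* double product at the end, in percent of the substrate charged, for each flask in turn (noon, spring, dawn)

Here is my own reckoning of the noon curve. Gamma's first reading, scaled to noon's reagent charge, gives substrate a starting half-life of roughly 0.234 min, so double product should climb steeply at first. At 0.833 min gamma reads 25.8% of the used substrate as double product. Carry that share to noon and the reagent balance closes with 4.62% of the substrate unreacted. That is the knee, and the curve should level there at 24.6%. Any later loss of double product that spends reagent lowers this figure, so watch the noon plateau.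

The forecast gives 29%, 12% and 3%, and for noon it says “the double product is stranded near its peak”. My noon level is lower than its figure; for spring and dawn I set no figure against it.

The flasks give 14.4%, 12.8% and 2.68%.

    substrate + reagent → single product (k = 0.180 /M/s)
    reagent + single product → double product (k = 0.0740 /M/s)
    reagent + double product → triple product (k = 0.0580 /M/s)
    single product → side product (k = 0.0320 /s)

In noon at 0.133 min, single product goes to side product 1.4 times as fast as it goes on to double product, and at 2.50 min side product stands at 66.2%. Noon's surplus of 20.0%, plus 11% of substrate left, less the reagent left, makes 28.0% spent beyond the first step; double product holds 14.4% of that. In spring the surplus is 100%, the same reckoning gives 77.1%, and double product holds 12.8%.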